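The numbers in the tables are calculated from invented constants, and the scatter is random.

Two closed, stirred vessels stand at constant temperature, charged alike except for the initiator, and you want the average chain length in each at the end.

| setting | green | grey | south-west | east |
|---|---|---|---|---|
| free monomer | 0.039 M | 0.039 M | 0.039 M | 0.039 M |
| protic impurity | 2.6 mM | 3.9 mM | 3.90 mM | 3.90 mM |
| initiator | 2.8 mol% | 2.8 mol% | 2.8 mol% | 8 mol% |
| stray impurity | 0.74 mM | 1.5 mM | 0.74 mM | 0.74 mM |
| remark | run made earlier | run made earlier |  |  |
| time |  |  | 4.0 d | 4.0 d |

- green (time / d: monomer in chains / %): 0.333: 12.1; 0.625: 17.9; 1.04: 23.5; 1.25: 28.0; 1.67: 33.0; 2.08: 34.2; 2.50: 37.3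
- grey (time / d: monomer in chains / %): 0.208: 0.9; 0.333: 1.4; 0.417: 2.8; 0.625: 5.3; 1.04: 6.7; 1.67: 9.3; 2.50: 11.2

(standard deviation of a reading: 1 percentage point)

- the average divides the monomer in chains by the number of chains begun, living and dead together
- the earlier runs were read with a standard deviation of 1 percentage point
- the earlier runs do not show the number of chains; that part of a forecast is a guess
- no earlier run changes the charge of initiator; that part of a forecast is a guess

* which of the two ends with the longer chains by the average number of monomer units in a chain (chains begun, living or dead) ("neither" if they lie within 10%) (south-west / east / neither)
* average number of monomer units in a chain (chains begun, living or dead) at the end, south-west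
* average number of monomer units in a chain (chains begun, living or dead) at the end, east

1. Count chains first. Assume each stray impurity spends one initiator before that initiator starts a chain. The assumption gives 0.352 mM in south-west and 2.38 mM in east. It is an estimate: in the grey run the stray impurity 1.5 mM exceeds the initiator 1.09 mM, yet at 2.50 d that run shows 11.2% in chains, so there some initiator gets past the stray impurity. Call this the excess initiator, initiator charged less stray impurity, and take it as the chains begun.

2. Now work with the fraction left. In the green run, the last reading has 37.3% in chains. If each protic impurity takes one free monomer, another 6.67% of the charge is gone. That leaves 56.0% free, a reading with its scatter.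

3. Read green's bend as a floor on free monomer, with chains giving monomer back, and assume the floor ignores the number of chains. This is a guess, since no run varies the initiator.

4. South-west and east each lose 10.0% to protic impurity on the same count, so I put each at 34.0% in chains, or 13.2 mM. Divide by the excess initiator: my figures are 37.6 for south-west and 5.57 for east, so south-west is longer.

5. The forecast also picks south-west, but with other lengths, 22 and 12, and it reads the bend otherwise than I do: “the active centres die within about 1–1.5 d”.

6. The flasks give 40.3 in south-west and 6.21 in east, so south-west has the longer chains.

    free monomer + initiator → living end + monomer in chains (k = 25.0 /M/h)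
    protic impurity + free monomer → quenched substrate (k = 38.0 /M/h)
    free monomer + living end → monomer in chains + living end, rate k3*[living end]*[free monomer] (k = 100 /M/h)
    2 free monomer → self-condensation product (k = 0.00410 /M/h)
    monomer in chains + living end → free monomer + living end, rate k5*[living end] as long as [monomer in chains] is above zero (k = 2.00 /h)
    initiator + stray impurity → spent initiator (k = 17000 /M/h)

In east at 4.00 d, monomer in chains is made and used up at a ratio of 0.999, and free monomer stands at 51.2% of the charge. That matches the equilibrium monomer concentration k5/k3 of 0.0200 M, or 51.3% of the charge. A neighbour flask, like east but with 32 mol% initiator, has excess initiator 11.7 mM and living end 0.0117 M. With 37.9% in chains, its average is 1.26.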